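**Structural features**

The target is a 2,5-diaryl-3,4-dimethyltetrahydrofuran. O1 lies between C2, which carries ring B, and C5, which carries ring A (4-hydroxyphenyl); C3 and C4 each carry a methyl group. Ring B is a 1,2,4-trisubstituted phenol: the tetrahydrofuran is para to the hydroxyl, and ortho to the hydroxyl sits a (2R)-1-arylpropan-2-yl chain that ends in ring C, a second 4-hydroxyphenyl. The ring holds four contiguous stereocentres (2R,3R,4S,5S): the aryl groups are 2,5-cis, the methyl groups 3,4-cis, and each aryl group is trans to the methyl beside it. The side-chain stereocentre lies too far from the ring to be relayed from it, so each half needs its own absolute control. Both ring C–O bonds are benzylic and para to an oxygen-bearing arene, so acids ionise them and hydrogenolysis can cut them; the three phenols must therefore be unmasked without a Lewis acid. The real difficulty is the 3,4-cis relation: C2 and C5 sit where thermodynamics places them once C3 and C4 are fixed, but the C3 substituent must lie cis to the C4 methyl. The key step uses the array O1–C5(ring A)–C4(CH3) with C2 at the aldehyde oxidation level: with a gem-diester on C3, this is what remains when an aldehyde oxygen opens a 2-aryl-3-methylcyclopropane-1,1-diester at its benzylic carbon and the malonate carbon closes onto the carbonyl carbon.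

**Logic of the disconnections**

23 from 22. The three aryl O–benzyl bonds are cut. Benzyl is preferred to methyl because hydrogenolysis is neutral, whereas a triple demethylation needs a Lewis acid or hot thiolate, which the doubly benzylic ring ethers would not survive. The skeleton is unchanged, but every earlier step is freed from phenol chemistry. The demand is that hydrogenolysis stops at the aryl benzyl ethers.

22 from 21, 20 and 19. The C3 methyl is traced back through CH2OMs and CH2OH to a C3 methyl ester. The ester makes C3 the one epimerisable centre of the ring and links the ring to malonate chemistry. The demand is a hydride displacement at a β-branched primary carbon, and that C3 is correct before the ester is reduced.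

19 from 18 and 17. A second ester is added at C3. The gem-diester is the acceptor the annulation needs, and it removes C3 as a stereocentre at the key step. The forward demand is a dealkoxycarbonylation followed by equilibration that places the remaining ester trans to the C2 aryl although cis to the C4 methyl, without opening the β-alkoxy ester.

17 from 6 and 16. The bonds O1–C5 and C2–C3 are cut. This divides the molecule into halves of similar size. The four-centre ring reduces to a cyclopropane with two centres and an aldehyde with one remote centre. The forward step must open 6 with inversion at the benzylic carbon and close 2,5-cis, and capture by 16 must outrun reversible opening of 6.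

6 from 3 and 5; 3 from 1 and 2; 5 from 4. Both cyclopropane bonds to the malonate carbon are cut. A concerted syn carbene addition turns Z geometry into the cis aryl/methyl relation, and the catalyst sets the absolute sense. A copper–bis(oxazoline) catalyst is preferred to a chiral dirhodium carboxylate, because acceptor/acceptor carbenes give weak induction with the latter. The demand for a geometrically pure Z alkene is met by cutting the aryl–alkenyl bond of 3 (stereoretentive coupling of 1 with 2) instead of relying on a photostationary mixture. 5 comes from 4 by diazo transfer.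

16 from 14, 13, 10 + 12, 9, 7 + 8, and 11. The C–CHO bond is cut back to a bromine placeholder para to the ring-B oxygen (14). The two C–H bonds at the side-chain centre are then cut to the trisubstituted alkene 13, so that one asymmetric hydrogenation sets the remote centre. Because E and Z alkenes would give opposite enantiomers, 13 is cut at the ring-B–alkenyl bond into 12 and the geometrically defined boronate 10. This stereospecific coupling replaces a carbonyl olefination, which would give a mixture. 10 comes from alkyne 9 by syn borylation, 9 from 7 and 8, and 12 from 11.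

**Other disconnections considered**

Alternative 1: Ring B would be built last. The cut removes two ring-B bonds: the bond from the carbon bearing the tetrahydrofuran to its CH neighbour, and the bond from the side-chain-bearing carbon to the CH between the two substituents. The forward step joins aldehyde A2 and ethynyl ketone A3 with pyrrolidine (enamine Michael addition to the alkyne terminus, then aldol condensation and aromatisation) to give phenol A1.
- In its favour: the 1,2,4-pattern follows from connectivity, and the ring-B phenol appears unprotected. The side-chain centre sits β to a ketone in A3 and could be set by a routine auxiliary alkylation; on that point it is better than the hindered-alkene hydrogenation of the chosen plan. Convergence is equal.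
- Against it: the step creates no stereocentre, so all four ring centres must be made beforehand in A2. The C2 substituent of A2 is an alkyl chain, so aryl-assisted ring constructions do not apply directly. A2 is a β-alkoxy aldehyde whose enamine can expel the ring oxygen in a geometrically allowed exo sense, which threatens C2. Rings A and C of A1 would still need deprotection beside the acid-labile ring.
- Overall it moves the stereochemical work elsewhere and would probably be longer.

Alternative 2: The cut is C2–C3 and C4–C5. SnCl4 would ionise the dioxolane acetal A5, the propenyl terminus would attack the oxocarbenium carbon, and a 1,2-shift of C5 would contract the ring to aldehyde A4.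
- In its favour: two C–C bonds and up to three ring centres form in one operation, against one C–O bond, one C–C bond and two centres in the chosen plan; on bond and stereocentre count it is the better. It uses the same kind of ring-B aldehyde. The formyl group of A4 needs no dealkoxycarbonylation, so the way to the methyl is about two steps shorter.
- Against it: the cation formed at C4 after the first bond is secondary and unstabilised, whereas the established cases have a stabilising substituent there. C5 carries a 4-alkoxyphenyl group, so the Lewis acid can ionise the C5–O bond and erase that centre. The formyl-bearing C4 is epimerisable and must end cis to the C3 methyl, the same contra-thermodynamic relation that the chosen plan faces at C3.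
- Mechanistically the chosen plan has closer precedent.

Alternative 3: The cut is the side-chain CH–CH2 bond. Rh2(S-PTTL)4 or its enantiomer would convert diazoester A7 to a carbene that inserts into the 4-methoxybenzyl ether C–H bond, giving cis-dihydrobenzofuran A6. Ester-to-methyl conversion and reductive opening of the benzylic C–O bond would then reveal the ring-B phenol and the side chain.
- In its favour: this insertion has strong precedent for enantio- and cis-selectivity. It sets the remote centre without a hindered-alkene hydrogenation and is at least the equal of step 8 in reliability of induction. The aryl bromide stays available for formylation.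
- Against it: it solves only the side chain, so the tetrahydrofuran still needs its own key step; it supplements the chosen disconnection and cannot replace it. The ring it closes is destroyed again. The surviving centre is benzylic and α to an ester, so any cis-to-trans epimerisation inverts it. Ester-to-methyl conversion, ring opening and reprotection cost about five more steps than coupling plus hydrogenation.

Key step: step 10

Assumption: the sense of induction in steps 3 and 8 is assigned by analogy with Z-1-arylpropenes and E-1,2-diarylpropenes; if either proved opposite, the mirror-image ligand would be used.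

Abbreviation in names: ArB = 4-(benzyloxy)-3-{(2R)-1-[4-(benzyloxy)phenyl]propan-2-yl}phenyl (ring B with side chain and ring C, both phenols benzylated).

**Route**

Step 1
Reactants: 1 4-(benzyloxy)phenylboronic acid; 2 (Z)-1-bromoprop-1-ene
Product: 3 (Z)-1-(benzyloxy)-4-(prop-1-en-1-yl)benzene
Conditions: Pd(PPh3)4 (3 mol%), K2CO3, THF/H2O, 60 °C, sealed tube
Reagents that add atoms: none
Why: Suzuki–Miyaura coupling of an alkenyl bromide proceeds with retention of alkene geometry, so the Z alkene should be obtained without a photochemical E/Z mixture.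

Step 2
Reactants: 4 dimethyl malonate
Product: 5 dimethyl 2-diazomalonate
Conditions: 4-acetamidobenzenesulfonyl azide, Et3N, MeCN, 0 °C to rt
Reagents that add atoms: 4-acetamidobenzenesulfonyl azide, CC(=O)Nc1ccc(cc1)S(=O)(=O)N=[N+]=[N-]
Why: Regitz diazo transfer to an active methylene compound; the acetamido reagent is the safer sulfonyl azide and its sulfonamide is removed by filtration.

Step 3
Reactants: 3 (Z)-1-(benzyloxy)-4-(prop-1-en-1-yl)benzene; 5 dimethyl 2-diazomalonate
Product: 6 dimethyl (2R,3R)-2-[4-(benzyloxy)phenyl]-3-methylcyclopropane-1,1-dicarboxylate (aryl and methyl cis)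
Conditions: Cu(MeCN)4PF6 (5 mol%), chiral bis(oxazoline) with a benzylic side arm on the bridging carbon (6 mol%), toluene, 50 °C, slow addition of 5
Reagents that add atoms: none
Why: Copper–bis(oxazoline) carbene transfer from a diazomalonate to a Z-1,2-disubstituted aryl alkene is a known asymmetric cyclopropanation. The concerted syn addition turns the Z geometry into the cis aryl/methyl relation, and the ligand selects the alkene face, setting both centres.

Step 4
Reactants: 7 1-(benzyloxy)-4-iodobenzene; 8 propyne
Product: 9 1-(benzyloxy)-4-(prop-1-yn-1-yl)benzene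
Conditions: Pd(PPh3)2Cl2 (2 mol%), CuI (4 mol%), Et3N, THF, rt, propyne as a THF solution
Reagents that add atoms: none
Why: Sonogashira coupling of an aryl iodide with a terminal alkyne at room temperature; the benzyl ether is inert.

Step 5
Reactants: 9 1-(benzyloxy)-4-(prop-1-yn-1-yl)benzene
Product: 10 (Z)-2-{1-[4-(benzyloxy)phenyl]prop-1-en-2-yl}-4,4,5,5-tetramethyl-1,3,2-dioxaborolane (boron trans to the aryl group)
Conditions: CuCl (5 mol%), Xantphos (6 mol%), NaOt-Bu (10 mol%), B2pin2, MeOH (2 equiv), THF, rt
Reagents that add atoms: bis(pinacolato)diboron, CC1(C)OB(OC1(C)C)B1OC(C)(C)C(C)(C)O1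
Why: Copper-catalysed borylation–protonation of an aryl alkyl alkyne: the boryl copper adds syn with copper at the aryl-bearing carbon and boron at the methyl-bearing carbon, and methanol protonates the C–Cu bond with retention, so one alkene geometry results.

Step 6
Reactants: 11 4-bromo-2-iodophenol
Product: 12 1-(benzyloxy)-4-bromo-2-iodobenzene
Conditions: BnBr, K2CO3, DMF, rt
Reagents that add atoms: benzyl bromide, BrCc1ccccc1
Why: Williamson ether synthesis on a phenoxide; the aryl halides are untouched.

Step 7
Reactants: 10 (Z)-alkenylboronate; 12 1-(benzyloxy)-4-bromo-2-iodobenzene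
Product: 13 (E)-1-(benzyloxy)-2-{1-[4-(benzyloxy)phenyl]prop-1-en-2-yl}-4-bromobenzene (the two aryl groups trans)
Conditions: Pd(dppf)Cl2 (3 mol%), K3PO4, dioxane/H2O, 60 °C
Reagents that add atoms: none
Why: Suzuki–Miyaura coupling with retention at the alkenyl carbon gives the E alkene as a single geometric isomer. Oxidative addition at C–I is much faster than at C–Br, so the bromine is kept for step 9.

Step 8
Reactants: 13 (E)-alkene
Product: 14 1-(benzyloxy)-2-{(2R)-1-[4-(benzyloxy)phenyl]propan-2-yl}-4-bromobenzene
Conditions: [Ir(cod)(L)]BArF (1–2 mol%; L = (S)-4-tert-butyl-2-[2-(di-o-tolylphosphanyl)phenyl]-4,5-dihydrooxazole, BArF = B[3,5-(CF3)2C6H3]4), H2 (50 bar), CH2Cl2, rt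
Reagents that add atoms: none
Why: Iridium–phosphinooxazoline asymmetric hydrogenation of an unfunctionalised E-1,2-diarylpropene, the standard substrate class for these catalysts; the chiral pocket selects the alkene face and sets the R centre. The cationic iridium hydride reduces neither the C–Br bond nor the benzyl ethers.

Step 9
Reactants: 14 (R)-aryl bromide
Product: 16 4-(benzyloxy)-3-{(2R)-1-[4-(benzyloxy)phenyl]propan-2-yl}benzaldehyde, via aryllithium 15 (not isolated)
Conditions: n-BuLi, THF, −78 °C; DMF; then 1 M HCl
Reagents that add atoms: N,N-dimethylformamide, CN(C)C=O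
Why: Bromine–lithium exchange at −78 °C is faster than any deprotonation of the benzyl ethers, and the aryllithium is formylated by DMF. The side-chain centre is not acidic and is untouched.

Step 10
Reactants: 6 cis-cyclopropane diester; 16 ring-B aldehyde (1.5 equiv, excess recovered)
Product: 17 dimethyl (2S,4S,5S)-5-[4-(benzyloxy)phenyl]-2-(ArB)-4-methyloxolane-3,3-dicarboxylate (aryl groups 2,5-cis; C4 methyl trans to the C5 aryl)
Conditions: Sn(OTf)2 (10 mol%), CH2Cl2, −20 to 0 °C, quench with Et3N
Reagents that add atoms: none
Why: Divalent tin triflate chelates the two esters of 6 and polarises the bond between the malonate carbon and the benzylic carbon; the carbonyl oxygen of 16 attacks the benzylic carbon anti to the departing malonate carbon (SN2-like), forming O1–C5 with inversion. The tin-bound malonate then adds to the oxocarbenium carbon and forms C2–C3; the closest known reaction type is the Lewis-acid-catalysed (3+2) annulation of 2-arylcyclopropane-1,1-diesters with aldehydes to 2,5-cis-tetrahydrofurans. The one ring closes by a 5-(enolexo)-endo-trig aldol-type collapse of a tight ion pair, which the short tether makes fast despite the nominally awkward endo geometry. C5 is controlled by the configuration of the benzylic carbon of 6 through inversion, and the cis aryl/methyl relation of 6 therefore becomes 4,5-trans. C2 is controlled by an envelope transition state with both aryl groups pseudo-equatorial, which gives 2,5-cis, and C4 is carried over unchanged from 6. The step needs capture by the aldehyde to be faster than reversible opening of the cyclopropane; the 4-benzyloxyphenyl donor accelerates both, so it is an asset and a liability. The electron-rich, para-alkoxy aldehyde 16 is a strong oxygen nucleophile, and its excess together with low temperature should secure stereospecific capture. Short reaction time and a basic quench guard the kinetic 2,5-cis product against Lewis-acid isomerisation.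

Step 11
Reactants: 17 tetrahydrofuran diester
Product: 18 methyl (2R,4S,5S)-5-[4-(benzyloxy)phenyl]-2-(ArB)-4-methyloxolane-3-carboxylate, mixture of C3 epimers
Conditions: LiCl, H2O, DMSO, 150 °C
Reagents that add atoms: none
Why: Krapcho dealkoxycarbonylation: chloride demethylates one ester, the carboxylate loses CO2 and water protonates the enolate. The medium is neutral, so the benzyl ethers and the benzylic ring ethers should survive; C3 is left to step 12.

Step 12
Reactants: 18 monoester, C3 epimer mixture
Product: 19 methyl (2R,3R,4S,5S)-5-[4-(benzyloxy)phenyl]-2-(ArB)-4-methyloxolane-3-carboxylate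
Conditions: NaOMe, MeOH/THF, 50 °C; minor epimer separated and resubmitted
Reagents that add atoms: none
Why: Base-mediated epimerisation through the ester enolate lets C3 settle with the ester trans to the bulky C2 aryl, which should outweigh the cis relation to the smaller C4 methyl; C2, C4 and C5 have no acidic hydrogen. Expulsion of the ring oxygen from the enolate would be the reverse of a 5-endo-trig closure and is geometrically hindered, so the ring should stay closed.

Step 13
Reactants: 19 (3R)-ester
Product: 20 [(2R,3S,4S,5S)-5-[4-(benzyloxy)phenyl]-2-(ArB)-4-methyloxolan-3-yl]methanol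
Conditions: LiAlH4, THF, 0 °C
Reagents that add atoms: none
Why: Hydride reduction of the ester to the primary alcohol; the reaction is fast at 0 °C, so the alkoxide-free ester is consumed before C3 can epimerise, and the ethers are inert.

Step 14
Reactants: 20 primary alcohol
Product: 21 [(2R,3S,4S,5S)-5-[4-(benzyloxy)phenyl]-2-(ArB)-4-methyloxolan-3-yl]methyl methanesulfonate
Conditions: MsCl, Et3N, CH2Cl2, 0 °C
Reagents that add atoms: methanesulfonyl chloride, CS(=O)(=O)Cl
Why: Sulfonylation of a primary alcohol under basic conditions, with no acid to touch the ring ethers.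

Step 15
Reactants: 21 mesylate
Product: 22 (2R,3R,4S,5S)-5-[4-(benzyloxy)phenyl]-2-(ArB)-3,4-dimethyloxolane
Conditions: LiEt3BH, THF, 0 to 50 °C
Reagents that add atoms: none
Why: SN2 displacement of a primary sulfonate by the strongly nucleophilic triethylborohydride, which tolerates β-branching; no stereocentre is involved and the aryl benzyl ethers are stable.

Step 16
Reactants: 22 tribenzyl ether
Product: 23 4-[(2R,3R,4S,5S)-5-(4-hydroxyphenyl)-3,4-dimethyloxolan-2-yl]-2-[(2R)-1-(4-hydroxyphenyl)propan-2-yl]phenol (target)
Conditions: H2 (1 atm), palladium on carbon (10%), EtOAc/MeOH, rt, stopped at full conversion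
Reagents that add atoms: none
Why: Hydrogenolysis of aryl benzyl ethers in a neutral medium is much faster than cleavage of the hindered secondary benzylic ring ethers, so the three phenols should be released with the ring and all five stereocentres intact.

**Compound list**

1 | 4-(benzyloxy)phenylboronic acid | OB(O)c1ccc(OCc2ccccc2)cc1 | starting material
2 | (Z)-1-bromoprop-1-ene | C/C=C\Br | starting material
3 | (Z)-1-(benzyloxy)-4-(prop-1-en-1-yl)benzene | C/C=C\c1ccc(OCc2ccccc2)cc1 | intermediate
4 | dimethyl malonate | COC(=O)CC(=O)OC | starting material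
5 | dimethyl 2-diazomalonate | COC(=O)C(=[N+]=[N-])C(=O)OC | intermediate
6 | dimethyl (2R,3R)-2-[4-(benzyloxy)phenyl]-3-methylcyclopropane-1,1-dicarboxylate | COC(=O)C1(C(=O)OC)[C@H](C)[C@@H]1c1ccc(OCc2ccccc2)cc1 | intermediate
7 | 1-(benzyloxy)-4-iodobenzene | Ic1ccc(OCc2ccccc2)cc1 | starting material
8 | propyne | CC#C | starting material
9 | 1-(benzyloxy)-4-(prop-1-yn-1-yl)benzene | CC#Cc1ccc(OCc2ccccc2)cc1 | intermediate
10 | (Z)-2-{1-[4-(benzyloxy)phenyl]prop-1-en-2-yl}-4,4,5,5-tetramethyl-1,3,2-dioxaborolane | C/C(B1OC(C)(C)C(C)(C)O1)=C\c1ccc(OCc2ccccc2)cc1 | intermediate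
11 | 4-bromo-2-iodophenol | Oc1ccc(Br)cc1I | starting material
12 | 1-(benzyloxy)-4-bromo-2-iodobenzene | Brc1ccc(OCc2ccccc2)c(I)c1 | intermediate
13 | (E)-1-(benzyloxy)-2-{1-[4-(benzyloxy)phenyl]prop-1-en-2-yl}-4-bromobenzene | C/C(c1cc(Br)ccc1OCc1ccccc1)=C\c1ccc(OCc2ccccc2)cc1 | intermediate
14 | 1-(benzyloxy)-2-{(2R)-1-[4-(benzyloxy)phenyl]propan-2-yl}-4-bromobenzene | Brc1ccc(OCc2ccccc2)c([C@H](C)Cc2ccc(OCc3ccccc3)cc2)c1 | intermediate
15 | [4-(benzyloxy)-3-{(2R)-1-[4-(benzyloxy)phenyl]propan-2-yl}phenyl]lithium | [Li]c1ccc(OCc2ccccc2)c([C@H](C)Cc2ccc(OCc3ccccc3)cc2)c1 | intermediate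
16 | 4-(benzyloxy)-3-{(2R)-1-[4-(benzyloxy)phenyl]propan-2-yl}benzaldehyde | O=Cc1ccc(OCc2ccccc2)c([C@H](C)Cc2ccc(OCc3ccccc3)cc2)c1 | intermediate
17 | dimethyl (2S,4S,5S)-5-[4-(benzyloxy)phenyl]-2-(ArB)-4-methyloxolane-3,3-dicarboxylate | COC(=O)C1(C(=O)OC)[C@H](C)[C@@H](c2ccc(OCc3ccccc3)cc2)O[C@H]1c1ccc(OCc2ccccc2)c([C@H](C)Cc2ccc(OCc3ccccc3)cc2)c1 | intermediate
18 | methyl (2R,4S,5S)-5-[4-(benzyloxy)phenyl]-2-(ArB)-4-methyloxolane-3-carboxylate, C3 epimer mixture | COC(=O)C1[C@H](C)[C@@H](c2ccc(OCc3ccccc3)cc2)O[C@H]1c1ccc(OCc2ccccc2)c([C@H](C)Cc2ccc(OCc3ccccc3)cc2)c1 | intermediate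
19 | methyl (2R,3R,4S,5S)-5-[4-(benzyloxy)phenyl]-2-(ArB)-4-methyloxolane-3-carboxylate | COC(=O)[C@@H]1[C@H](C)[C@@H](c2ccc(OCc3ccccc3)cc2)O[C@H]1c1ccc(OCc2ccccc2)c([C@H](C)Cc2ccc(OCc3ccccc3)cc2)c1 | intermediate
20 | [(2R,3S,4S,5S)-5-[4-(benzyloxy)phenyl]-2-(ArB)-4-methyloxolan-3-yl]methanol | OC[C@@H]1[C@H](C)[C@@H](c2ccc(OCc3ccccc3)cc2)O[C@H]1c1ccc(OCc2ccccc2)c([C@H](C)Cc2ccc(OCc3ccccc3)cc2)c1 | intermediate
21 | [(2R,3S,4S,5S)-5-[4-(benzyloxy)phenyl]-2-(ArB)-4-methyloxolan-3-yl]methyl methanesulfonate | CS(=O)(=O)OC[C@@H]1[C@H](C)[C@@H](c2ccc(OCc3ccccc3)cc2)O[C@H]1c1ccc(OCc2ccccc2)c([C@H](C)Cc2ccc(OCc3ccccc3)cc2)c1 | intermediate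
22 | (2R,3R,4S,5S)-5-[4-(benzyloxy)phenyl]-2-(ArB)-3,4-dimethyloxolane | C[C@@H]1[C@H](C)[C@@H](c2ccc(OCc3ccccc3)cc2)O[C@H]1c1ccc(OCc2ccccc2)c([C@H](C)Cc2ccc(OCc3ccccc3)cc2)c1 | intermediate
23 | 4-[(2R,3R,4S,5S)-5-(4-hydroxyphenyl)-3,4-dimethyloxolan-2-yl]-2-[(2R)-1-(4-hydroxyphenyl)propan-2-yl]phenol | C[C@@H]1[C@H](C)[C@@H](c2ccc(O)cc2)O[C@H]1c1ccc(O)c([C@H](C)Cc2ccc(O)cc2)c1 | target

**Step count and least certain steps**

Total: 16 steps. Longest linear sequence: 12 steps (4, 5, 7, 8, 9, 10, 11–16).

Step 10 (key step). The most likely failure is loss of stereospecificity at the benzylic carbon. The 4-benzyloxyphenyl group stabilises the ring-opened zwitterion, so the Lewis acid can open and reclose the cyclopropane before the aldehyde captures it. Only the benzylic centre relaxes; the methyl-bearing centre cannot. Part of the material would then be captured with the opposite configuration at C5. A slower 2,5-cis to 2,5-trans drift by reversible C2–C3 cleavage is possible on long exposure. The fallback replaces kinetic control at C5 by thermodynamic control. It sets out from 6 and 16 and returns at 22.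
- The annulation is run as before, and the C5 epimer, dimethyl (2S,4S,5R)-5-[4-(benzyloxy)phenyl]-2-(ArB)-4-methyloxolane-3,3-dicarboxylate F1, is carried on, alone or mixed with 17.
- The chemistry of steps 11–15 converts it through the monoester epimer mixture F2, the (3R)-ester F3, the alcohol F4 and the mesylate F5 into the C5-epimeric dimethyloxolane F6.
- F6 is treated with catalytic BF3·OEt2 in CH2Cl2 at −20 °C. Reversible ionisation of the benzylic C–O bonds equilibrates C2 and C5. With the 3,4-cis methyl groups fixed, the isomer with each aryl trans to its neighbouring methyl is the thermodynamic sink, and that isomer is 22.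

Step 12. The thermodynamic bias may be insufficient: the ester is asked to sit cis to the C4 methyl in order to be trans to the C2 aryl, and the equilibrium may leave a substantial share of the wrong epimer. The fallback uses kinetic control and a stereoretentive excision. It sets out from 18 and returns at 22, in the same number of steps as steps 12–15.
- The enolate of 18 (LDA, THF, −78 °C) is methylated with MeI on the face away from the C2 aryl, giving methyl (2S,3S,4S,5S)-5-[4-(benzyloxy)phenyl]-2-(ArB)-3,4-dimethyloxolane-3-carboxylate F7.
- LiAlH4 gives the neopentyl alcohol F8, and the periodinane DMP oxidises it to the aldehyde F9.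
- Tsuji–Wilkinson decarbonylation with stoichiometric RhCl(PPh3)3 in hot toluene replaces the formyl group by hydrogen with retention and delivers 22.

Step 3. Face discrimination by the copper carbene on this Z alkene may be incomplete, which would lower the enantiomeric purity of every ring centre. The fallback sets out from 3 and 5 and returns at 6. The cyclopropanation is run with achiral Rh2(esp)2, which reliably gives the racemic cis-cyclopropane. The enantiomers are then separated by preparative chromatography on a chiral stationary phase, and the unwanted dimethyl (2S,3S)-2-[4-(benzyloxy)phenyl]-3-methylcyclopropane-1,1-dicarboxylate F10 is discarded.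

Step 8. The ortho-benzyloxy group twists ring B out of the alkene plane, which can slow turnover and weaken face discrimination. The fallback replaces asymmetric catalysis by resolution. It sets out from 13 and returns at 14. 13 is hydrogenated with achiral [Ir(cod)(PCy3)(py)]PF6 under H2, which spares C–Br and O–benzyl. The racemate is resolved on a chiral stationary phase, removing the (S)-enantiomer of the bromide, F11.

Step 16. Over-reduction is the risk: hydrogenolysis of the benzylic ring C–O bonds at C2 or C5 could compete once the phenols are free and the arenes are more electron-rich. The fallback sets out from 22 and returns at 23. Pd(OAc)2, Et3SiH and Et3N in CH2Cl2 convert aryl benzyl ethers into silyl ethers under basic conditions without hydrogen gas, giving the tris(triethylsilyl) ether F12. n-Bu4NF in THF then releases 23.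

**Further compounds**

F1 | step 10 | dimethyl (2S,4S,5R)-5-[4-(benzyloxy)phenyl]-2-(ArB)-4-methyloxolane-3,3-dicarboxylate | COC(=O)C1(C(=O)OC)[C@H](C)[C@H](c2ccc(OCc3ccccc3)cc2)O[C@H]1c1ccc(OCc2ccccc2)c([C@H](C)Cc2ccc(OCc3ccccc3)cc2)c1
F2 | step 10 | methyl (2R,4S,5R)-5-[4-(benzyloxy)phenyl]-2-(ArB)-4-methyloxolane-3-carboxylate, C3 epimer mixture | COC(=O)C1[C@H](C)[C@H](c2ccc(OCc3ccccc3)cc2)O[C@H]1c1ccc(OCc2ccccc2)c([C@H](C)Cc2ccc(OCc3ccccc3)cc2)c1
F3 | step 10 | methyl (2R,3R,4S,5R)-5-[4-(benzyloxy)phenyl]-2-(ArB)-4-methyloxolane-3-carboxylate | COC(=O)[C@@H]1[C@H](C)[C@H](c2ccc(OCc3ccccc3)cc2)O[C@H]1c1ccc(OCc2ccccc2)c([C@H](C)Cc2ccc(OCc3ccccc3)cc2)c1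
F4 | step 10 | [(2R,3S,4S,5R)-5-[4-(benzyloxy)phenyl]-2-(ArB)-4-methyloxolan-3-yl]methanol | OC[C@@H]1[C@H](C)[C@H](c2ccc(OCc3ccccc3)cc2)O[C@H]1c1ccc(OCc2ccccc2)c([C@H](C)Cc2ccc(OCc3ccccc3)cc2)c1
F5 | step 10 | [(2R,3S,4S,5R)-5-[4-(benzyloxy)phenyl]-2-(ArB)-4-methyloxolan-3-yl]methyl methanesulfonate | CS(=O)(=O)OC[C@@H]1[C@H](C)[C@H](c2ccc(OCc3ccccc3)cc2)O[C@H]1c1ccc(OCc2ccccc2)c([C@H](C)Cc2ccc(OCc3ccccc3)cc2)c1
F6 | step 10 | (2R,3R,4S,5R)-5-[4-(benzyloxy)phenyl]-2-(ArB)-3,4-dimethyloxolane | C[C@@H]1[C@H](C)[C@H](c2ccc(OCc3ccccc3)cc2)O[C@H]1c1ccc(OCc2ccccc2)c([C@H](C)Cc2ccc(OCc3ccccc3)cc2)c1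
F7 | step 12 | methyl (2S,3S,4S,5S)-5-[4-(benzyloxy)phenyl]-2-(ArB)-3,4-dimethyloxolane-3-carboxylate | COC(=O)[C@@]1(C)[C@H](C)[C@@H](c2ccc(OCc3ccccc3)cc2)O[C@H]1c1ccc(OCc2ccccc2)c([C@H](C)Cc2ccc(OCc3ccccc3)cc2)c1
F8 | step 12 | [(2S,3R,4S,5S)-5-[4-(benzyloxy)phenyl]-2-(ArB)-3,4-dimethyloxolan-3-yl]methanol | OC[C@@]1(C)[C@H](C)[C@@H](c2ccc(OCc3ccccc3)cc2)O[C@H]1c1ccc(OCc2ccccc2)c([C@H](C)Cc2ccc(OCc3ccccc3)cc2)c1
F9 | step 12 | (2S,3S,4S,5S)-5-[4-(benzyloxy)phenyl]-2-(ArB)-3,4-dimethyloxolane-3-carbaldehyde | O=C[C@@]1(C)[C@H](C)[C@@H](c2ccc(OCc3ccccc3)cc2)O[C@H]1c1ccc(OCc2ccccc2)c([C@H](C)Cc2ccc(OCc3ccccc3)cc2)c1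
F10 | step 3 | dimethyl (2S,3S)-2-[4-(benzyloxy)phenyl]-3-methylcyclopropane-1,1-dicarboxylate | COC(=O)C1(C(=O)OC)[C@@H](C)[C@H]1c1ccc(OCc2ccccc2)cc1
F11 | step 8 | 1-(benzyloxy)-2-{(2S)-1-[4-(benzyloxy)phenyl]propan-2-yl}-4-bromobenzene | Brc1ccc(OCc2ccccc2)c([C@@H](C)Cc2ccc(OCc3ccccc3)cc2)c1
F12 | step 16 | tris(triethylsilyl) ether of 23: (2R,3R,4S,5S)-3,4-dimethyl-5-[4-(triethylsilyloxy)phenyl]-2-{4-(triethylsilyloxy)-3-[(2R)-1-[4-(triethylsilyloxy)phenyl]propan-2-yl]phenyl}oxolane | C[C@@H]1[C@H](C)[C@@H](c2ccc(O[Si](CC)(CC)CC)cc2)O[C@H]1c1ccc(O[Si](CC)(CC)CC)c([C@H](C)Cc2ccc(O[Si](CC)(CC)CC)cc2)c1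
A1 | alternative 1 | 4-[(2R,3R,4S,5S)-5-(4-methoxyphenyl)-3,4-dimethyloxolan-2-yl]-2-[(2R)-1-(4-methoxyphenyl)propan-2-yl]phenol | C[C@@H]1[C@H](C)[C@@H](c2ccc(OC)cc2)O[C@H]1c1ccc(O)c([C@H](C)Cc2ccc(OC)cc2)c1
A2 | alternative 1 | 2-[(2S,3R,4S,5S)-5-(4-methoxyphenyl)-3,4-dimethyloxolan-2-yl]acetaldehyde | C[C@@H]1[C@H](C)[C@@H](c2ccc(OC)cc2)O[C@H]1CC=O
A3 | alternative 1 | (5R)-6-(4-methoxyphenyl)-5-methylhex-1-yn-3-one | C#CC(=O)C[C@H](C)Cc1ccc(OC)cc1
A4 | alternative 2 | (2R,3R,4S,5S)-5-(4-methoxyphenyl)-2-{4-methoxy-3-[(2R)-1-(4-methoxyphenyl)propan-2-yl]phenyl}-3-methyloxolane-4-carbaldehyde (ring locants as used for the target) | C[C@@H]1[C@H](C=O)[C@@H](c2ccc(OC)cc2)O[C@H]1c1ccc(OC)c([C@H](C)Cc2ccc(OC)cc2)c1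
A5 | alternative 2 | 2-{4-methoxy-3-[(2R)-1-(4-methoxyphenyl)propan-2-yl]phenyl}-4-(4-methoxyphenyl)-5-[(E)-prop-1-en-1-yl]-1,3-dioxolane, configured at the aryl-bearing ring carbon that becomes C5; the other two ring centres are not carried into the product | C/C=C/C1OC(c2ccc(OC)c([C@H](C)Cc3ccc(OC)cc3)c2)O[C@@H]1c1ccc(OC)cc1
A6 | alternative 3 | methyl (2R,3S)-5-bromo-2-(4-methoxyphenyl)-2,3-dihydro-1-benzofuran-3-carboxylate (cis) | COC(=O)[C@@H]1[C@H](c2ccc(OC)cc2)Oc2ccc(Br)cc21
A7 | alternative 3 | methyl 2-{5-bromo-2-[(4-methoxybenzyl)oxy]phenyl}-2-diazoacetate | COC(=O)C(=[N+]=[N-])c1cc(Br)ccc1OCc1ccc(OC)cc1
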